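## Analysis of the target

The target 42 is a ten-membered carbocycle. Ring atoms are numbered C1–C10; C11–C13 are the 2-propenyl unit on C1 (C12 the methylene, C13 the acetoxymethyl carbon), C14 is the hydroxymethyl carbon on C8 and C15 the acyloxymethyl carbon on C4. The ring holds an E trisubstituted C4=C5 alkene and a C8–C9 oxirane in which the ring bonds C7–C8 and C9–C10 are trans, with C14H2OH on the quaternary C8. C3 carries a senecioate and C15 a (2R,3S)-3-hydroxy-2-methylbutanoate. In this numbering the ring stereocentres are 1S, 3R, 8S and 9R. C1 and C3 are 1,3-related across C2 and lie on one face, whereas C8 and C9 are remote from them and cannot be set from C1/C3 by simple induction. The sensitive parts are the oxirane, which faces the C4=C5 alkene across the ring and cyclises transannularly under acid, three different esters (a primary allylic acetate, an enoate that deconjugates under strong base, a β-hydroxy ester) and four oxygens (C3, C13, C14, C15) that must be told apart. The strategy rests on one feature: C4 and C9 lie opposite each other, C9 bears oxygen and C5 is the alkene carbon next to C4. A temporary C4–C9 bond therefore gives a decalin (ring A: C4–C5–C6–C7–C8–C9; ring B: C4–C3–C2–C1–C10–C9) in which a C9 alkoxide and a C5 leaving group are 1,3-related and can be expelled against each other.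

## Retrosynthetic reasoning

**42 to 40.** The oxirane and the free C14 hydroxyl are traced to the spiro-epoxy alcohol 40 (oxirane C8–C14, hydroxyl on C9) through a Payne rearrangement (41), followed by desilylation. The C9 alkoxide attacks C8 with inversion, so the trans oxirane arises stereospecifically and no E-configured C8=C9 ring alkene is needed. The trans oxirane requires the threo isomer of the epoxy alcohol; the erythro isomer would give the oxirane with C7 and C10 cis.

**40 to 28.** A hydroxyl-directed epoxidation of a C9 carbinol always gives the erythro isomer (oxygen delivered syn to the hydroxyl, C9–H eclipsing C7). A direct sequence of reduction, directed epoxidation and migration would therefore end in the wrong oxirane. C9 is instead set last, by reagent-controlled reduction of the epoxy ketone 39. The three esters are put on before that (29 to 39, with acid 35), because the acetonide must be removed with acid before the acid-labile C8–C9 oxirane exists.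

**28 to 25.** C8 is set on the enone 25 through a sacrificial C9 carbinol of the opposite configuration (26), directed epoxidation (27) and re-oxidation. The hydroxyl-directed reagent touches only the C8=C14 alkene among the four alkenes present.

**25 to 23 (key disconnection).** The ten-membered ring is traced to the trans-decalin hydroxy mesylate 23 by re-forming the C4–C9 bond. Forward, the C9 alkoxide expels the C5 mesylate with cleavage of C4–C9. This cut gives the ring without a cyclisation, and it fixes the alkene geometry through the rigid chair: C3 is anti to C6 about C4–C5, so C15 ends cis to C6.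

**23 to 18.** The equatorial C5 oxygen comes from a ketone (21) by reduction directed by the axial C9 hydroxyl. The trans ring fusion is the demanding point. Any carbon nucleophile, tethered or not, would attack a ring-B C9 ketone from the face away from the axial C15 arm and give the cis-fused carbinol, whose accessible chair would lead to the Z alkene. The C8–C9 bond is therefore made first as an alkene (enal 18), and the C9 oxygen is delivered last, from the same open face, by epoxidation (19). A Wharton transposition then moves the double bond to C8=C14 and leaves the oxygen on C9.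

**18 to 13 and 14.** Ring A is cut at C8=C9 (aldol condensation of keto aldehyde 17) and at C5–C6 (addition of the four-carbon Grignard reagent 15, from 14, to the aldehyde 13). Only the six-membered closure is geometrically possible for 17.

**13 to 8.** All four neighbours of C4 are oxygenated, so C4 is taken as the central carbon of a 1,3-dione (8). C15 comes from hydroxymethylation and C5 from a dithianyl group as masked formyl (9, 10). The meso dione 10 is desymmetrised by an oxazaborolidine reduction that sets C3 and C4, and C1 relative to them (11). The acetonide 12 then locks ring B with C15 axial.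

**8 to 1 and 5.** The 2-propenyl unit is built from the ester carbon of 1 (C11) by amide formation, addition of the alkoxymethyl carbanion from stannane 5 (C13) and methylenation (C12). This is done while the dione protects itself as its enolate.

**35 to 30 and 31.** The side-chain acid is cut at C2'–C3' (syn aldol with auxiliary control).

## Alternatives that were turned down

**Alternative 1:** The ring is cut at C1–C10. Forward, the sodium enolate of a C11 N-acyl oxazolidinone displaces a C10 allylic bromide at high dilution and gives the ten-membered (E,E)-diene A1; the auxiliary sets C1.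
- For: both ring alkenes come with defined geometry from acyclic chemistry. The E C8=C9 allylic alcohol would later give the trans oxirane in a single reagent-controlled epoxidation. On the C8/C9 problem this route is stronger than the chosen one, which needs five operations.
- Against: a ten-membered ring must be closed by SN2 attack of an α-branched imide enolate. Medium-ring strain and the entropic cost favour oligomers, O-alkylation and loss of the allylic bromide, while the enolate is thermally fragile. The face demanded by the auxiliary must also suit the tether that already carries C3.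
- After closure the C11 carbonyl still needs two carbons to become C(=CH2)CH2OAc, and three silyl ethers must be told apart on a sensitive diene.
- Comparison: the chosen route obtains the ring by cleaving a bond of a rigid bicycle, with no dilution, and the alkene geometry follows from a chair. It pays with a longer oxirane endgame.

**Alternative 2:** The ring is cut at C8–C9. Forward, a divalent vanadium reductant couples a C9 aldehyde with a C8 ketone (pinacol closure) to the 8,9-diol A2, which already carries all three esters.
- For: this is the most convergent end of all. The diol would close to the oxirane by C9 sulfonylation with inversion, without an epoxide migration. In step count after ring formation it is as strong as or stronger than the chosen route.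
- Against: two stereocentres are made at once on a flexible chain with only the remote C1/C3 to guide them, and only one of four diastereomers serves. A medium-ring pinacol closure competes with intermolecular coupling. The low-valent metal threatens the enoate and the allylic esters.
- Comparison: the chosen route sets C8 by intramolecular oxygen delivery and C9 by a chiral reagent, one at a time.

**Alternative 3:** The ring is cut at C1–C2 through a [3,3] shift. Forward, heating a twelve-membered cyclic enol ether contracts it to the ten-membered C3 ketone A3, creating C1 and the C11=C12 alkene.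
- For: direct closure of the strained ring is avoided, the shift is concerted and the C8=C9 alkene is again E, so the oxirane is easy.
- Against: A3 has C1 as its only stereocentre, and the precursor has no sp3 centre in the ring to bias the transition state, so the absolute configuration needs an outside source. The C3 ketone must later be reduced with 1,3-control across a flexible ring. The macrocyclic enol ether requires a macrolactonisation and a carbonyl methylenation. The vinylsilane and three different benzyl-type and trityl ethers add protecting-group steps.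
- Comparison: the chosen route sets C1 and C3 together on a six-membered ring, where conformational control is predictable.

Key step: step 17

Remark: 3, 14 and 30 are taken as purchasable, and in each oxazaborolidine reduction the more substituted flank of the carbonyl (C4 in 10, C8 in 25 and 39) is taken to act as the large group. β denotes the face of ring B that carries the C1 side chain, and "PMB" is 4-methoxybenzyl.

## Steps

**Step 1**
Reactants: 1 methyl 3,5-dioxocyclohexane-1-carboxylate
Product: 2 N-methoxy-N-methyl-3,5-dioxocyclohexane-1-carboxamide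
Conditions: MeNHOMe·HCl, iPrMgCl (4 equiv), THF, −20 to 0 °C; aq. HCl
Reagents that add atoms: N,O-dimethylhydroxylamine hydrochloride, CNOC.Cl
Why: Ester aminolysis by the chloromagnesium amide (N-methoxy-N-methylamide formation); the acidic 1,3-dione is first converted into its magnesium enolate, which shields both ring carbonyl groups.

**Step 2**
Reactants: 3 (tributylstannyl)methanol; 4 4-methoxybenzyl chloride
Product: 5 tributyl({[(4-methoxyphenyl)methoxy]methyl})stannane
Conditions: NaH, Bu4NI (cat.), THF/DMF, 0 °C to rt
Reagents that add atoms: none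
Why: Williamson ether synthesis of a primary alkoxide with a reactive benzylic chloride.

**Step 3**
Reactants: 2 N-methoxy-N-methyl-3,5-dioxocyclohexane-1-carboxamide; 5 tributyl({[(4-methoxyphenyl)methoxy]methyl})stannane
Product: 7 5-{[(4-methoxyphenyl)methoxy]acetyl}cyclohexane-1,3-dione, via {[(4-methoxyphenyl)methoxy]methyl}lithium 6 (not isolated)
Conditions: 5, n-BuLi, THF, −78 °C; add lithium enolate of 2 (LiN(SiMe3)2, THF, −78 °C); −78 to −40 °C; aq. NH4Cl
Reagents that add atoms: none
Why: Tin–lithium exchange gives the α-alkoxy organolithium, which adds once to the N-methoxy-N-methylamide because the chelated tetrahedral adduct persists until work-up (ketone synthesis); the dione is again masked as its enolate.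

**Step 4**
Reactants: 7 5-{[(4-methoxyphenyl)methoxy]acetyl}cyclohexane-1,3-dione
Product: 8 5-{3-[(4-methoxyphenyl)methoxy]prop-1-en-2-yl}cyclohexane-1,3-dione
Conditions: Ph3PCH3Br, KOC(CH3)3 (3.2 equiv), THF, 0 °C to rt; acidify
Reagents that add atoms: methyltriphenylphosphonium bromide, C[P+](c1ccccc1)(c1ccccc1)c1ccccc1.[Br-]
Why: Wittig methylenation of the side-chain ketone creates C11=C12; one equivalent of ylide is spent on the dione, whose enolate does not react with the ylide.

**Step 5**
Reactants: 8 5-{3-[(4-methoxyphenyl)methoxy]prop-1-en-2-yl}cyclohexane-1,3-dione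
Product: 9 2-(1,3-dithian-2-yl)-5-{3-[(4-methoxyphenyl)methoxy]prop-1-en-2-yl}cyclohexane-1,3-dione
Conditions: 1,3-dithiane, N-chlorosuccinimide, CH2Cl2, 0 °C; then 8, 2,6-lutidine, 0 °C to rt
Reagents that add atoms: 1,3-dithiane, C1CSCSC1
Why: C-alkylation of the enolised dione at C4 by the 1,3-dithian-2-ylium ion, a formyl cation equivalent released from 2-chloro-1,3-dithiane; the soft cation should end on carbon as the stable product.

**Step 6**
Reactants: 9 2-(1,3-dithian-2-yl)-5-{3-[(4-methoxyphenyl)methoxy]prop-1-en-2-yl}cyclohexane-1,3-dione
Product: 10 cis-2-(1,3-dithian-2-yl)-2-(hydroxymethyl)-5-{3-[(4-methoxyphenyl)methoxy]prop-1-en-2-yl}cyclohexane-1,3-dione (hydroxymethyl and the 5-substituent on the same face; achiral)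
Conditions: aq. CH2O (37%), Et3N (cat.), THF, 0 °C to rt
Reagents that add atoms: formaldehyde, C=O
Why: Aldol addition (hydroxymethylation) of the 2-substituted dione makes C4 quaternary; the bulky dithianyl group should sit equatorial and the small hydroxymethyl axial, cis to the equatorial C1 side chain, and because the addition is reversible this isomer should prevail.

**Step 7**
Reactants: 10 cis-2-(1,3-dithian-2-yl)-2-(hydroxymethyl)-5-{3-[(4-methoxyphenyl)methoxy]prop-1-en-2-yl}cyclohexane-1,3-dione
Product: 11 2-(1,3-dithian-2-yl)-3-hydroxy-2-(hydroxymethyl)-5-{3-[(4-methoxyphenyl)methoxy]prop-1-en-2-yl}cyclohexan-1-one with the C3 hydroxyl, C15 and the C1 side chain all β (C1 and C3 as in 42)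
Conditions: (S)-2-methyl-CBS-oxazaborolidine (0.2 equiv), catecholborane (3 equiv), toluene/CH2Cl2, −78 to −40 °C
Reagents that add atoms: none
Why: Corey–Bakshi–Shibata reduction used to desymmetrise a meso 2,2-disubstituted 1,3-dione; the catalyst reads each carbonyl as quaternary C4 (large) against CH2 (small), and only at C3 does the face it demands coincide with the open face anti to the axial hydroxymethyl arm, so hydride should enter there and give the equatorial C3 hydroxyl cis to C15. This sets C3 and C4 and, with them, C1.

**Step 8**
Reactants: 11 the β-hydroxy ketone of step 7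
Product: 12 C3–O/C15–O isopropylidene acetal of 11 (cis-fused 1,3-dioxane; dithianyl on C4 α; C9 ketone)
Conditions: Me2C(OMe)2, PPTS (cat.), acetone, rt
Reagents that add atoms: 2,2-dimethoxypropane, COC(C)(C)OC
Why: Acetal exchange on the cis 1,3-diol; the six-membered acetal locks ring B with C15 axial and the C5 arm equatorial.

**Step 9**
Reactants: 12 the acetonide of step 8
Product: 13 the corresponding C4 carbaldehyde (C5 = CHO; acetonide, C9 ketone, PMB ether)
Conditions: MeI, CaCO3, MeCN/H2O (9:1), 45 °C
Reagents that add atoms: water, O
Why: S-alkylative hydrolysis of the dithioacetal under neutral conditions, which should leave the acetonide and the PMB ether untouched; the β-keto aldehyde cannot enolise at C4.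

**Step 10**
Reactants: 13 the aldehyde of step 9; 14 4-chlorobutan-1-ol
Product: 16 diol with a C5 carbinol bearing the 4-hydroxybutyl chain (both C5 epimers), via 4-(chloromagnesiooxy)butylmagnesium chloride 15 (not isolated)
Conditions: 14, iPrMgCl (1 equiv), THF, −20 °C; Mg, THF, reflux; then 13, THF, −78 °C; aq. NH4Cl
Reagents that add atoms: none
Why: Grignard addition to the aldehyde, which reacts far faster than the hindered ring ketone at −78 °C; the C5 configuration does not matter because C5 is oxidised next.

**Step 11**
Reactants: 16 the diol of step 10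
Product: 17 keto aldehyde with C4 bearing the 5-oxopentanoyl chain (C5 ketone, C14 aldehyde) beside the C9 ketone
Conditions: DMP (3 equiv), NaHCO3, CH2Cl2, 0 °C to rt
Reagents that add atoms: none
Why: Dess–Martin oxidation of the secondary C5 and the primary C14 alcohol under buffered, non-basic conditions that a non-enolisable 1,3-diketone should survive.

**Step 12**
Reactants: 17 the keto aldehyde of step 11
Product: 18 bicyclic enal (ring A closed; C5 ketone; C8=C9 alkene bearing the C14 formyl group; acetonide and PMB ether unchanged)
Conditions: Bn2NH·CF3CO2H (0.3 equiv), toluene, 50 °C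
Reagents that add atoms: none
Why: Intramolecular aldol condensation through the enamine of the aldehyde (6-enolexo-exo-trig); C8 can reach only the C9 carbonyl through a six-membered transition state, and dehydration gives the conjugated enal.

**Step 13**
Reactants: 18 the enal of step 12
Product: 19 8,9-epoxy aldehyde with the oxirane on the α face (C9–O trans to C15)
Conditions: H2O2 (30%), NaOH (cat.), MeOH, 0 °C
Reagents that add atoms: hydrogen peroxide, OO
Why: Nucleophilic (Weitz–Scheffer) epoxidation of the enal; hydroperoxide should add to C9 from the face away from the axial C15 arm on the adjacent quaternary C4, which places the C9 oxygen trans to C15.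

**Step 14**
Reactants: 19 the epoxy aldehyde of step 13
Product: 21 trans-decalin β-hydroxy ketone (C9–OH α and axial; C8 exocyclic methylene; C5 ketone), via epoxy aldehyde hydrazone 20 (not isolated)
Conditions: N2H4·H2O (1.5 equiv), AcOH (cat.), MeOH, 0 °C to rt
Reagents that add atoms: none
Why: Wharton transposition of an α,β-epoxy aldehyde: the hydrazone opens the oxirane at C8, loss of N2 leaves C14 as a methylene on C8 and the oxygen on C9 with its configuration untouched, which is the tertiary allylic alcohol of the trans-fused decalin. The hindered C5 ketone should condense with hydrazine much more slowly than the aldehyde.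

**Step 15**
Reactants: 21 the β-hydroxy ketone of step 14
Product: 22 trans-decalin diol (C5–OH β and equatorial; C9–OH α and axial)
Conditions: Me4NBH(OAc)3, MeCN/AcOH (1:1), −20 °C
Reagents that add atoms: none
Why: Hydroxyl-directed reduction of a β-hydroxy ketone to the anti 1,3-diol: the axial C9 hydroxyl binds boron and delivers hydride to C5 from its own face, so the new C5 hydroxyl is equatorial and cis to C15.

**Step 16**
Reactants: 22 the diol of step 15
Product: 23 trans-decalin hydroxy mesylate (C5–OMs β, equatorial; C9–OH α; C8 methylene; C3/C15 acetonide; C13 PMB ether)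
Conditions: MsCl (1.2 equiv), Et3N, CH2Cl2, 0 °C
Reagents that add atoms: methanesulfonyl chloride, CS(=O)(=O)Cl
Why: Sulfonylation through sulfene; only the secondary C5 hydroxyl should react, the tertiary allylic C9 hydroxyl being too hindered.

**Step 17 (key step)**
Reactants: 23 the hydroxy mesylate of step 16
Product: 25 ten-membered (E)-C4=C5 cyclodecenone with C9 ketone and C8 exocyclic methylene (C3/C15 acetonide, C13 PMB ether), via potassium C9-alkoxide 24 (not isolated)
Conditions: KOC(CH3)3 (1.1 equiv), THF, 0 °C; pH 7 phosphate buffer
Reagents that add atoms: none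
Why: tert-Butoxide deprotonates the tertiary C9 hydroxyl to alkoxide 24. In the trans-decalin chair an oxygen lone pair, the C4–C9 ring-fusion bond and the equatorial C5–O bond are antiperiplanar, so C9=O and C4=C5 form while C4–C9 breaks and mesylate leaves in one concerted step; this is a Grob fragmentation, whose closest known cases are decalin-1,3-diol monosulfonates giving (E)-cyclodec-5-enones. The ten-membered ring is not closed by a cyclisation but uncovered by cleaving the bond shared by rings A and B, so no dilution is needed and the only new skeletal bond is the π bond. No stereocentre is created; C1 and C3 are carried through and C4, C5 and C9 are erased. The selectivity needed is the E geometry, and the rigid trans fusion secures it because C3 is anti and C15 gauche to C6 about C4–C5. Oxetane formation and elimination towards C6 lack the required alignment with an equatorial leaving group. The α-methylene ketone produced is base-sensitive, hence the small excess of base, the low temperature and the immediate reduction in step 18.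

**Step 18**
Reactants: 25 the enone of step 17
Product: 26 C9 allylic alcohol (C9 configuration opposite to that of 42; C8=C14 methylene)
Conditions: (R)-2-methyl-CBS-oxazaborolidine (0.2 equiv), catecholborane (1.5 equiv), toluene, −78 °C
Reagents that add atoms: none
Why: Corey–Bakshi–Shibata reduction of an α-substituted enone with the alkenyl flank as the large group; the reagent sets C9 in the sense that is needed only to steer the next step.

**Step 19**
Reactants: 26 the allylic alcohol of step 18
Product: 27 erythro spiro-epoxy alcohol (oxirane C8–C14; C9–OH as in 26)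
Conditions: VO(acac)2 (5 mol%), t-BuOOH, CH2Cl2, 0 °C
Reagents that add atoms: tert-butyl hydroperoxide, CC(C)(C)OO
Why: Hydroxyl-directed epoxidation through the vanadium alkoxide–peroxide complex reacts only at the allylic C8=C14 alkene; for a 1,1-disubstituted allylic alcohol oxygen is delivered syn to the hydroxyl with C9–H eclipsing C7 (A(1,2) strain), which gives the erythro isomer and hence the required C8 configuration.

**Step 20**
Reactants: 27 the epoxy alcohol of step 19
Product: 28 spiro-epoxy ketone (C9 ketone; C8 configured; acetonide and PMB ether)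
Conditions: DMP, NaHCO3, CH2Cl2, 0 °C
Reagents that add atoms: none
Why: Dess–Martin oxidation removes the auxiliary C9 centre; the quaternary C8 cannot epimerise.

**Step 21**
Reactants: 28 the epoxy ketone of step 20
Product: 29 diol (C3–OH, C15–OH; E C4=C5; spiro-epoxy ketone; C13 PMB ether)
Conditions: AcOH/H2O/THF (3:1:1), 40 °C
Reagents that add atoms: none
Why: Acid hydrolysis of the isopropylidene acetal, placed before the C8–C9 oxirane exists; the spiro-oxirane next to a carbonyl is much less prone to acid opening.

**Step 22**
Reactants: 30 (R)-4-benzyl-3-propanoyl-1,3-oxazolidin-2-one; 31 acetaldehyde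
Product: 33 (R)-4-benzyl-3-[(2R,3S)-3-hydroxy-2-methylbutanoyl]-1,3-oxazolidin-2-one, via dibutylboron Z-enolate 32 (not isolated)
Conditions: Bu2BOTf, iPr2NEt, CH2Cl2, −78 to 0 °C; MeCHO, −78 °C; H2O2, pH 7 buffer, MeOH
Reagents that add atoms: none
Why: Evans syn aldol: the Z boron enolate reacts through a chair transition state on the face left open by the auxiliary, which sets C2' (R) and C3' (S).

**Step 23**
Reactants: 33 the aldol adduct of step 22
Product: 34 its 3'-O-triethylsilyl ether
Conditions: Et3SiCl, imidazole, DMF, 0 °C
Reagents that add atoms: chlorotriethylsilane, CC[Si](Cl)(CC)CC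
Why: Silylation of the secondary alcohol; the silyl ether blocks self-acylation and β-elimination in the later esterification.

**Step 24**
Reactants: 34 the silyl ether of step 23
Product: 35 (2R,3S)-2-methyl-3-[(triethylsilyl)oxy]butanoic acid
Conditions: LiOH, H2O2, THF/H2O, 0 °C; Na2SO3; HCl to pH 3
Reagents that add atoms: hydrogen peroxide, OO
Why: Hydroperoxide attacks the exocyclic imide carbonyl selectively (auxiliary cleavage) without epimerising C2'.

**Step 25**
Reactants: 29 the diol of step 21; 35 the acid of step 24
Product: 36 C15 ester of 29 with acid 35 (C3–OH free)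
Conditions: EDC·HCl, DMAP (0.1 equiv), CH2Cl2, −20 to 0 °C
Reagents that add atoms: none
Why: Carbodiimide esterification; the primary allylic C15 hydroxyl should react well ahead of the secondary C3 hydroxyl.

**Step 26**
Reactants: 36 the mono-ester of step 25
Product: 37 C3 3-methylbut-2-enoate of 36
Conditions: 3-methylbut-2-enoyl chloride, pyridine, CH2Cl2, 0 °C
Reagents that add atoms: 3-methylbut-2-enoyl chloride, CC(C)=CC(=O)Cl
Why: Acylation of the secondary allylic alcohol with pyridine as the only base, mild enough to avoid the vinylketene path that would deconjugate the enoate.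

**Step 27**
Reactants: 37 the diester of step 26
Product: 38 C13 primary allylic alcohol
Conditions: DDQ, CH2Cl2/pH 7 buffer, 0 °C
Reagents that add atoms: none
Why: Oxidative cleavage of the PMB ether under buffered conditions that the esters, the silyl ether and the epoxy ketone should tolerate.

**Step 28**
Reactants: 38 the alcohol of step 27
Product: 39 C13 acetate (spiro-epoxy ketone carrying all three esters)
Conditions: Ac2O, pyridine, DMAP (cat.), CH2Cl2, 0 °C
Reagents that add atoms: acetic anhydride, CC(=O)OC(C)=O
Why: Acetylation of the only free hydroxyl.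

**Step 29**
Reactants: 39 the epoxy ketone of step 28
Product: 40 threo spiro-epoxy alcohol (C9–OH configured as C9 in 42)
Conditions: (S)-2-methyl-CBS-oxazaborolidine (0.3 equiv), catecholborane (1.5 equiv), toluene, −78 °C
Reagents that add atoms: none
Why: Corey–Bakshi–Shibata reduction with the quaternary oxirane carbon C8 as the large group; the reagent must override the substrate's own preference for the erythro alcohol, and catecholborane at −78 °C should not touch esters or alkenes.

**Step 30**
Reactants: 40 the threo epoxy alcohol of step 29
Product: 41 3'-O-triethylsilyl ether of 42 (C8–C9 oxirane, C14–OH)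
Conditions: KOC(CH3)3 (0.2 equiv), THF, −20 to 0 °C; pH 7 buffer
Reagents that add atoms: none
Why: Payne rearrangement: the C9 alkoxide opens the spiro-oxirane at C8 with inversion, giving the more substituted oxirane and the primary alkoxide; from the threo isomer C7 and C10 end trans, as in the target.

**Step 31**
Reactants: 41 the silyl ether of step 30
Product: 42 the target
Conditions: Bu4NF, AcOH (1:1), THF, 0 °C to rt
Reagents that add atoms: none
Why: Fluoride desilylation buffered with acetic acid, so that neither the oxirane nor the esters meet free acid or alkoxide.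

## Compound list

1 | methyl 3,5-dioxocyclohexane-1-carboxylate | COC(=O)C1CC(=O)CC(=O)C1 | starting material
2 | N-methoxy-N-methyl-3,5-dioxocyclohexane-1-carboxamide | CON(C)C(=O)C1CC(=O)CC(=O)C1 | intermediate
3 | (tributylstannyl)methanol | CCCC[Sn](CCCC)(CCCC)CO | starting material
4 | 4-methoxybenzyl chloride | COc1ccc(CCl)cc1 | starting material
5 | tributyl({[(4-methoxyphenyl)methoxy]methyl})stannane | CCCC[Sn](CCCC)(CCCC)COCc1ccc(OC)cc1 | intermediate
6 | {[(4-methoxyphenyl)methoxy]methyl}lithium (not isolated) | [Li]COCc1ccc(OC)cc1 | intermediate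
7 | 5-{[(4-methoxyphenyl)methoxy]acetyl}cyclohexane-1,3-dione | COc1ccc(COCC(=O)C2CC(=O)CC(=O)C2)cc1 | intermediate
8 | 5-{3-[(4-methoxyphenyl)methoxy]prop-1-en-2-yl}cyclohexane-1,3-dione | C=C(COCc1ccc(OC)cc1)C1CC(=O)CC(=O)C1 | intermediate
9 | 2-(1,3-dithian-2-yl)-5-{3-[(4-methoxyphenyl)methoxy]prop-1-en-2-yl}cyclohexane-1,3-dione | C=C(COCc1ccc(OC)cc1)C1CC(=O)C(C2SCCCS2)C(=O)C1 | intermediate
10 | cis-2-(1,3-dithian-2-yl)-2-(hydroxymethyl)-5-{3-[(4-methoxyphenyl)methoxy]prop-1-en-2-yl}cyclohexane-1,3-dione (meso) | C=C(COCc1ccc(OC)cc1)[C@H]1CC(=O)[C@](CO)(C2SCCCS2)C(=O)C1 | intermediate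
11 | ring-B hydroxy ketone (C3–OH, C15 and C1 side chain β; dithianyl α; C9 ketone) | C=C(COCc1ccc(OC)cc1)[C@H]1C[C@@H](O)[C@](CO)(C2SCCCS2)C(=O)C1 | intermediate
12 | C3/C15 acetonide of 11 | C=C(COCc1ccc(OC)cc1)[C@H]1C[C@H]2OC(C)(C)OC[C@@]2(C3SCCCS3)C(=O)C1 | intermediate
13 | C4 carbaldehyde (C5 = CHO), acetonide, C9 ketone | C=C(COCc1ccc(OC)cc1)[C@H]1C[C@H]2OC(C)(C)OC[C@@]2(C=O)C(=O)C1 | intermediate
14 | 4-chlorobutan-1-ol | OCCCCCl | starting material
15 | 4-(chloromagnesiooxy)butylmagnesium chloride (not isolated) | Cl[Mg]CCCCO[Mg]Cl | intermediate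
16 | C5,C14-diol (C5 epimers) | C=C(COCc1ccc(OC)cc1)[C@H]1C[C@H]2OC(C)(C)OC[C@@]2(C(O)CCCCO)C(=O)C1 | intermediate
17 | C5,C9-diketo C14-aldehyde | C=C(COCc1ccc(OC)cc1)[C@H]1C[C@H]2OC(C)(C)OC[C@@]2(C(=O)CCCC=O)C(=O)C1 | intermediate
18 | bicyclic enal (C8=C9, C14 formyl, C5 ketone) | C=C(COCc1ccc(OC)cc1)[C@H]1C[C@H]2OC(C)(C)OC[C@]23C(=O)CCC(C=O)=C3C1 | intermediate
19 | α-8,9-epoxy aldehyde | C=C(COCc1ccc(OC)cc1)[C@H]1C[C@H]2OC(C)(C)OC[C@]23C(=O)CC[C@]4(C=O)O[C@@]43C1 | intermediate
20 | hydrazone of 19 (not isolated) | C=C(COCc1ccc(OC)cc1)[C@H]1C[C@H]2OC(C)(C)OC[C@]23C(=O)CC[C@]4(C=NN)O[C@@]43C1 | intermediate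
21 | trans-decalin β-hydroxy ketone (C9–OH α, C8 methylene, C5 ketone) | C=C(COCc1ccc(OC)cc1)[C@H]1C[C@H]2OC(C)(C)OC[C@]23C(=O)CCC(=C)[C@@]3(O)C1 | intermediate
22 | trans-decalin diol (C5–OH β-equatorial, C9–OH α-axial) | C=C(COCc1ccc(OC)cc1)[C@H]1C[C@H]2OC(C)(C)OC[C@]23[C@@H](O)CCC(=C)[C@@]3(O)C1 | intermediate
23 | trans-decalin hydroxy mesylate (fragmentation precursor) | C=C(COCc1ccc(OC)cc1)[C@H]1C[C@H]2OC(C)(C)OC[C@]23[C@@H](OS(C)(=O)=O)CCC(=C)[C@@]3(O)C1 | intermediate
24 | potassium C9-alkoxide of 23 (not isolated) | C=C(COCc1ccc(OC)cc1)[C@H]1C[C@H]2OC(C)(C)OC[C@]23[C@@H](OS(C)(=O)=O)CCC(=C)[C@@]3([O-])C1.[K+] | intermediate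
25 | ten-membered (E)-C4=C5 enone (C9 ketone, C8 methylene, acetonide, PMB ether) | C=C(COCc1ccc(OC)cc1)[C@H]1C[C@H]2OC(C)(C)OC/C2=C\CCC(=C)C(=O)C1 | intermediate
26 | C9 allylic alcohol (C9 opposite to 42) | C=C(COCc1ccc(OC)cc1)[C@H]1C[C@H]2OC(C)(C)OC/C2=C\CCC(=C)[C@@H](O)C1 | intermediate
27 | erythro spiro-epoxy alcohol | C=C(COCc1ccc(OC)cc1)[C@H]1C[C@H]2OC(C)(C)OC/C2=C\CC[C@@]3(CO3)[C@@H](O)C1 | intermediate
28 | spiro-epoxy ketone (acetonide, PMB ether) | C=C(COCc1ccc(OC)cc1)[C@H]1C[C@H]2OC(C)(C)OC/C2=C\CC[C@@]3(CO3)C(=O)C1 | intermediate
29 | C3,C15-diol of the epoxy ketone | C=C(COCc1ccc(OC)cc1)[C@H]1C[C@@H](O)/C(CO)=C/CC[C@@]3(CO3)C(=O)C1 | intermediate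
30 | (R)-4-benzyl-3-propanoyl-1,3-oxazolidin-2-one | CCC(=O)N1[C@H](Cc2ccccc2)COC1=O | starting material
31 | acetaldehyde | CC=O | starting material
32 | dibutylboron Z-enolate of 30 (not isolated) | C/C=C(\OB(CCCC)CCCC)N1[C@H](Cc2ccccc2)COC1=O | intermediate
33 | (R)-4-benzyl-3-[(2R,3S)-3-hydroxy-2-methylbutanoyl]-1,3-oxazolidin-2-one | O=C([C@H](C)[C@H](C)O)N1[C@H](Cc2ccccc2)COC1=O | intermediate
34 | 3'-O-triethylsilyl ether of 33 | O=C([C@H](C)[C@H](C)O[Si](CC)(CC)CC)N1[C@H](Cc2ccccc2)COC1=O | intermediate
35 | (2R,3S)-2-methyl-3-[(triethylsilyl)oxy]butanoic acid | O=C(O)[C@H](C)[C@H](C)O[Si](CC)(CC)CC | intermediate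
36 | C15 ester (C3–OH free) | C=C(COCc1ccc(OC)cc1)[C@H]1C[C@@H](O)/C(COC(=O)[C@H](C)[C@H](C)O[Si](CC)(CC)CC)=C/CC[C@@]3(CO3)C(=O)C1 | intermediate
37 | C3 senecioate, C15 ester, C13 PMB ether | C=C(COCc1ccc(OC)cc1)[C@H]1C[C@@H](OC(=O)C=C(C)C)/C(COC(=O)[C@H](C)[C@H](C)O[Si](CC)(CC)CC)=C/CC[C@@]3(CO3)C(=O)C1 | intermediate
38 | C13 alcohol | C=C(CO)[C@H]1C[C@@H](OC(=O)C=C(C)C)/C(COC(=O)[C@H](C)[C@H](C)O[Si](CC)(CC)CC)=C/CC[C@@]3(CO3)C(=O)C1 | intermediate
39 | C13 acetate (epoxy ketone with three esters) | C=C(COC(C)=O)[C@H]1C[C@@H](OC(=O)C=C(C)C)/C(COC(=O)[C@H](C)[C@H](C)O[Si](CC)(CC)CC)=C/CC[C@@]3(CO3)C(=O)C1 | intermediate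
40 | threo spiro-epoxy alcohol | C=C(COC(C)=O)[C@H]1C[C@@H](OC(=O)C=C(C)C)/C(COC(=O)[C@H](C)[C@H](C)O[Si](CC)(CC)CC)=C/CC[C@@]3(CO3)[C@H](O)C1 | intermediate
41 | 3'-O-triethylsilyl ether of the target | C=C(COC(C)=O)[C@H]1C[C@@H](OC(=O)C=C(C)C)/C(COC(=O)[C@H](C)[C@H](C)O[Si](CC)(CC)CC)=C/CC[C@@]2(CO)O[C@@H]2C1 | intermediate
42 | CNP0227102.1 | C=C(COC(C)=O)[C@H]1C[C@@H](OC(=O)C=C(C)C)/C(COC(=O)[C@H](C)[C@H](C)O)=C/CC[C@@]2(CO)O[C@@H]2C1 | target

## Step count and least certain steps

Total: 31 steps. Longest linear sequence: 27 steps (1 to 42 through steps 1, 3–21 and 25–31). Stannane 5 takes one further step and acid 35 three.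

**Step 17 (key step).** The fragmentation itself is well aligned. The danger lies after it: the exocyclic α-methylene ketone can isomerise into the ring or take up tert-butoxide in conjugate fashion while base is still present. The fallback sets out from 22 and returns at 28. The exocyclic alkene is epoxidised before the fragmentation: VO(acac)2/t-BuOOH on 22 should deliver oxygen from the axial C9 hydroxyl to the same face of C8=C14 and give spiro-epoxy diol F1. Mesylation gives epoxy mesylate F2, and KOC(CH3)3 fragments F2 as before but releases epoxy ketone 28 directly. The alkoxide cannot open the oxirane on the way, because the two C–O bonds are cis on ring A. No α-methylene ketone then meets base, and steps 18–20 fall away.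

**Step 7.** Discrimination between the two carbonyl groups may be eroded if the boronated primary hydroxyl delivers hydride internally or ties up the catalyst. The fallback sets out from 10 and returns at 12. The primary hydroxyl is silylated (t-BuMe2SiCl, imidazole) to silyl ether F3, which is reduced as in step 7 to hydroxy ketone silyl ether F4. The silyl ether is then cleaved and the acetonide closed in one acid-catalysed operation (camphorsulfonic acid, MeOH, then Me2C(OMe)2) to give 12.

**Step 13.** Hydroperoxide addition to the hindered, tetrasubstituted enal may stall or lose its facial preference. The fallback sets out from 18 and returns at 21.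
- Luche reduction of the aldehyde (NaBH4, CeCl3·7H2O, MeOH, −78 °C) gives allylic alcohol F5.
- Peracid epoxidation (m-CPBA, NaHCO3), an electrophilic oxidant that attacks away from the angular substituent, gives epoxy alcohol F6.
- Iodination (I2, PPh3, imidazole) gives epoxy iodide F7.
- Reductive opening with Zn dust in AcOH/EtOH gives 21.

**Step 29.** The reagent works against the substrate's preference for the erythro alcohol, so diastereoselectivity may be eroded. The fallback sets out from 39 and returns at 40. Chelation-controlled reduction with Zn(BH4)2 follows the substrate's own bias and gives erythro alcohol F8. Mitsunobu inversion with formic acid (PPh3, diisopropyl azodicarboxylate) gives threo formate F9. Methanolysis of the formate (KHCO3, MeOH, 0 °C), which should spare the acetate, gives 40.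

**Step 30.** The alkoxides may transfer acyl groups, most readily from the primary allylic acetate, before the epoxide migration is complete. The fallback sets out from 37 and returns at 41.
- 37, which has no acetate, is reduced as in step 29 to threo epoxy alcohol F10.
- The Payne rearrangement is run there and gives hydroxy epoxide F11.
- The PMB ether is removed (DDQ) to give diol F12.
- Only the unhindered allylic C13 hydroxyl is acetylated (AcCl, 2,4,6-collidine, −78 °C) to give 41; the neopentyl-type C14 hydroxyl next to the quaternary oxirane carbon should react more slowly.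

## Further compounds

F1 | step 17 | spiro-epoxy diol (C8–C14 oxirane syn to C9–OH; C5–OH, C9–OH) | C=C(COCc1ccc(OC)cc1)[C@H]1C[C@H]2OC(C)(C)OC[C@]23[C@@H](O)CC[C@@]4(CO4)[C@@]3(O)C1
F2 | step 17 | spiro-epoxy hydroxy mesylate | C=C(COCc1ccc(OC)cc1)[C@H]1C[C@H]2OC(C)(C)OC[C@]23[C@@H](OS(C)(=O)=O)CC[C@@]4(CO4)[C@@]3(O)C1
F3 | step 7 | tert-butyldimethylsilyl ether of 10 | C=C(COCc1ccc(OC)cc1)[C@H]1CC(=O)[C@](CO[Si](C)(C)C(C)(C)C)(C2SCCCS2)C(=O)C1
F4 | step 7 | tert-butyldimethylsilyl ether of 11 (primary oxygen silylated) | C=C(COCc1ccc(OC)cc1)[C@H]1C[C@@H](O)[C@](CO[Si](C)(C)C(C)(C)C)(C2SCCCS2)C(=O)C1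
F5 | step 13 | bicyclic allylic alcohol (C14–OH, C8=C9, C5 ketone) | C=C(COCc1ccc(OC)cc1)[C@H]1C[C@H]2OC(C)(C)OC[C@]23C(=O)CCC(CO)=C3C1
F6 | step 13 | α-8,9-epoxy C14 alcohol | C=C(COCc1ccc(OC)cc1)[C@H]1C[C@H]2OC(C)(C)OC[C@]23C(=O)CC[C@]4(CO)O[C@@]43C1
F7 | step 13 | α-8,9-epoxy C14 iodide | C=C(COCc1ccc(OC)cc1)[C@H]1C[C@H]2OC(C)(C)OC[C@]23C(=O)CC[C@]4(CI)O[C@@]43C1
F8 | step 29 | erythro spiro-epoxy alcohol (C9 epimer of 40) | C=C(COC(C)=O)[C@H]1C[C@@H](OC(=O)C=C(C)C)/C(COC(=O)[C@H](C)[C@H](C)O[Si](CC)(CC)CC)=C/CC[C@@]3(CO3)[C@@H](O)C1
F9 | step 29 | C9 formate of 40 | C=C(COC(C)=O)[C@H]1C[C@@H](OC(=O)C=C(C)C)/C(COC(=O)[C@H](C)[C@H](C)O[Si](CC)(CC)CC)=C/CC[C@@]3(CO3)[C@H](OC=O)C1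
F10 | step 30 | threo spiro-epoxy alcohol with C13 PMB ether | C=C(COCc1ccc(OC)cc1)[C@H]1C[C@@H](OC(=O)C=C(C)C)/C(COC(=O)[C@H](C)[C@H](C)O[Si](CC)(CC)CC)=C/CC[C@@]3(CO3)[C@H](O)C1
F11 | step 30 | C8–C9 oxirane with C14–OH and C13 PMB ether | C=C(COCc1ccc(OC)cc1)[C@H]1C[C@@H](OC(=O)C=C(C)C)/C(COC(=O)[C@H](C)[C@H](C)O[Si](CC)(CC)CC)=C/CC[C@@]2(CO)O[C@@H]2C1
F12 | step 30 | C13,C14-diol with C8–C9 oxirane | C=C(CO)[C@H]1C[C@@H](OC(=O)C=C(C)C)/C(COC(=O)[C@H](C)[C@H](C)O[Si](CC)(CC)CC)=C/CC[C@@]2(CO)O[C@@H]2C1
A1 | alternative 1 | ten-membered (E,E)-diene with C1 N-acyl oxazolidinone, C3 triethylsilyl, C15 tert-butyldimethylsilyl and C14 tert-butyldiphenylsilyl ethers | O=C([C@H]1C[C@@H](O[Si](CC)(CC)CC)/C(CO[Si](C)(C)C(C)(C)C)=C/CC/C(CO[Si](c2ccccc2)(c2ccccc2)C(C)(C)C)=C/C1)N1[C@H](Cc2ccccc2)COC1=O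
A2 | alternative 2 | ten-membered 8,9-diol with the three esters in place and a C14 PMB ether | C=C(COC(C)=O)[C@H]1C[C@@H](OC(=O)C=C(C)C)/C(COC(=O)[C@H](C)[C@H](C)O[Si](CC)(CC)CC)=C/CC[C@@](COCc2ccc(OC)cc2)(O)[C@@H](O)C1
A3 | alternative 3 | ten-membered (E,E)-dienone with C3 ketone, C1 stereocentre and C12 vinylsilane | C[Si](C)(c1ccccc1)/C=C(\COCc1ccc(OC)c(OC)c1)[C@H]1CC(=O)/C(COC(c2ccccc2)(c2ccccc2)c2ccccc2)=C/CC/C(COCc2ccc(OC)cc2)=C/C1
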